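## Retrosynthetic overview

1. The lower dihydroflavonol unit (its three rings and both stereocentres) is not built: it is (+)-taxifolin 1, carried as its 7,3',4'-tribenzyl ether 2.
2. The upper unit is cut back to an open chalcone: acetophenone 3 gives dibenzyl ether 4, and 4 plus aldehyde 5 gives chalcone 6 (Claisen–Schmidt).
3. Key disconnection: the C3–C8'' bond and the O1–C2 bond of the upper unit are cut together. Forward, phenol oxidation of 6 joins its α-carbon to C8 of 2, and the chalcone 2'-OH closes quinone methide 7 to the 2,3-trans flavanone 8, the way chalcone and flavanoid units are thought to be coupled and cyclised in the plant.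
4. Ring order: all rings of the lower unit come from 1, the aromatic rings of the upper unit from 3 and 5, and ring C of the upper unit is the only ring formed, last, in the coupling step.
5. Global hydrogenolysis of 8 gives the target 9.

Assumption: the two 2,3-trans diastereomers formed in step 4 (upper unit 2S,3R or 2R,3S, lower unit 2R,3R in both) are separable by preparative HPLC; the route has not been run.

Locants: unprimed = upper flavanone unit, double-primed = lower taxifolin unit. The target is (2S,3R,2''R,3''R), with the upper unit 2,3-trans.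

## Route

Step 1
Reactants: 1 (+)-taxifolin, (2R,3R)-2-(3,4-dihydroxyphenyl)-3,5,7-trihydroxy-2,3-dihydro-4H-chromen-4-one
Product: 2 (2R,3R)-7-(benzyloxy)-2-[3,4-bis(benzyloxy)phenyl]-3,5-dihydroxy-2,3-dihydro-4H-chromen-4-one (7,3',4'-tri-O-benzyltaxifolin)
Conditions: BnBr (3.3 equiv), K2CO3 (3.5 equiv), DMF, 0 °C to rt, Ar, 16 h
Reagents that add atoms: benzyl bromide, BrCc1ccccc1
Why: Williamson etherification of the three acidic phenols only, because the 5-OH is hydrogen-bonded to the C4 carbonyl and the secondary 3-OH is not deprotonated by K2CO3; C2 and C3 from the chiral pool are untouched, and the 7-O-benzyl group later stops the 7-oxygen from closing a five-membered ring onto the quinone methide.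

Step 2
Reactants: 3 2,4,6-trihydroxyacetophenone
Product: 4 1-[2,4-bis(benzyloxy)-6-hydroxyphenyl]ethan-1-one
Conditions: BnBr (2.05 equiv), K2CO3 (2.2 equiv), acetone, reflux, 6 h
Reagents that add atoms: benzyl bromide, BrCc1ccccc1
Why: Williamson etherification of the 4-OH and one of the two equivalent ortho-OH groups, while the remaining ortho-OH is hydrogen-bonded to the acetyl carbonyl and stays free; no stereocentre.

Step 3
Reactants: 4 1-[2,4-bis(benzyloxy)-6-hydroxyphenyl]ethan-1-one; 5 3-(benzyloxy)-4-hydroxybenzaldehyde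
Product: 6 (E)-1-[2,4-bis(benzyloxy)-6-hydroxyphenyl]-3-[3-(benzyloxy)-4-hydroxyphenyl]prop-2-en-1-one
Conditions: KOH (50% aq, 10 equiv), EtOH, rt to 40 °C, 48 h; then 1 M HCl, 0 °C, to pH 4
Reagents that add atoms: none
Why: Claisen–Schmidt (crossed aldol) condensation with E1cB dehydration to the E-enone; the chalcone stays open as its bis-phenolate and is isolated by cold, mildly acidic work-up; no stereocentre.

Step 4
Reactants: 6 (E)-1-[2,4-bis(benzyloxy)-6-hydroxyphenyl]-3-[3-(benzyloxy)-4-hydroxyphenyl]prop-2-en-1-one; 2 7,3',4'-tri-O-benzyltaxifolin (3 equiv, excess recovered)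
Product: 8 (2S,3R)-5,7-bis(benzyloxy)-2-[3-(benzyloxy)-4-hydroxyphenyl]-3-[(2R,3R)-7-(benzyloxy)-2-[3,4-bis(benzyloxy)phenyl]-3,5-dihydroxy-4-oxo-3,4-dihydro-2H-chromen-8-yl]-2,3-dihydro-4H-chromen-4-one, via p-quinone methide 7 (not isolated)
Conditions: Ag2O (1.2 equiv), CH2Cl2/HFIP 4:1, 0 °C to rt, dark, Ar, 6 added over 8 h; Celite filtration; SiO2, then preparative HPLC (separation of the two trans diastereomers)
Reagents that add atoms: none
Why: Proposed new method: Ag2O (monovalent silver, two one-electron equivalents) oxidises only the acidic guaiacyl-type 4-OH of 6, since the 2'-OH of 6 and the 5-OH of 2 are hydrogen-bonded to carbonyl groups; the phenoxyl radical has high spin density at the α-carbon, as at C8 of a ferulate, and the electron-rich C8 of 2 (para to its free 5-OH, used in excess while 6 is kept dilute to suppress chalcone self-coupling) bonds there; a second one-electron oxidation with loss of H+ rearomatises ring A of the taxifolin unit and leaves p-quinone methide 7, whose methide carbon is attacked by the only hydroxyl within reach, the chalcone 2'-OH (6-exo oxa-1,6-addition), closing ring C with both aryl groups equatorial (2,3-trans, and C3–H can epimerise to this arrangement); the taxifolin stereocentres are too remote to bias the face, so the (2S,3R) and (2R,3S) trans products form in about equal amounts and 8 is the (2S,3R) isomer taken by HPLC and assigned by CD; closest known reaction type: Ag2O-mediated oxidative β-coupling of 4-hydroxycinnamoyl phenols with quinone-methide trapping (8–5 dihydrobenzofuran neolignans, flavonolignans from taxifolin and coniferyl alcohol) and oxidative cross-coupling of an easily oxidised phenol with a nucleophilic arene in HFIP.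

Step 5
Reactants: 8 hexabenzyl ether of the target (name as in step 4)
Product: 9 (2S,3R)-2-(3,4-dihydroxyphenyl)-3-[(2R,3R)-2-(3,4-dihydroxyphenyl)-3,5,7-trihydroxy-4-oxo-3,4-dihydro-2H-chromen-8-yl]-5,7-dihydroxy-2,3-dihydro-4H-chromen-4-one (target, EANPDB:THYM_00006)
Conditions: H2 (1 atm), 10% Pd/C, THF/MeOH 1:1, rt, 8 h; filtration; Sephadex LH-20 (MeOH)
Reagents that add atoms: none
Why: Hydrogenolysis of six aryl benzyl ethers under neutral conditions, which leaves the two chiral-pool centres and the two centres from step 4 unepimerised; the aryl ketones and the cyclic benzylic C2–O bonds are reduced far more slowly than O-benzyl groups.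

## Compound list

1 | (+)-taxifolin, (2R,3R)-2-(3,4-dihydroxyphenyl)-3,5,7-trihydroxy-2,3-dihydro-4H-chromen-4-one | Oc1cc(O)c2c(c1)O[C@H](c1ccc(O)c(O)c1)[C@@H](O)C2=O | starting material
2 | (2R,3R)-7-(benzyloxy)-2-[3,4-bis(benzyloxy)phenyl]-3,5-dihydroxy-2,3-dihydro-4H-chromen-4-one | C(Oc1cc(O)c2c(c1)O[C@H](c1ccc(OCc3ccccc3)c(OCc3ccccc3)c1)[C@@H](O)C2=O)c1ccccc1 | intermediate
3 | 2,4,6-trihydroxyacetophenone | CC(=O)c1c(O)cc(O)cc1O | starting material
4 | 1-[2,4-bis(benzyloxy)-6-hydroxyphenyl]ethan-1-one | CC(=O)c1c(O)cc(OCc2ccccc2)cc1OCc1ccccc1 | intermediate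
5 | 3-(benzyloxy)-4-hydroxybenzaldehyde | O=Cc1ccc(O)c(OCc2ccccc2)c1 | starting material
6 | (E)-1-[2,4-bis(benzyloxy)-6-hydroxyphenyl]-3-[3-(benzyloxy)-4-hydroxyphenyl]prop-2-en-1-one | O=C(/C=C/c1ccc(O)c(OCc2ccccc2)c1)c1c(O)cc(OCc2ccccc2)cc1OCc1ccccc1 | intermediate
7 | (2R,3R)-7-(benzyloxy)-8-{1-[2,4-bis(benzyloxy)-6-hydroxyphenyl]-3-[3-(benzyloxy)-4-oxocyclohexa-2,5-dien-1-ylidene]-1-oxopropan-2-yl}-2-[3,4-bis(benzyloxy)phenyl]-3,5-dihydroxy-2,3-dihydro-4H-chromen-4-one (p-quinone methide, both epimers at the new CH, not isolated) | O=C(c1c(O)cc(OCc2ccccc2)cc1OCc1ccccc1)C(C=C1C=CC(=O)C(OCc2ccccc2)=C1)c1c(OCc2ccccc2)cc(O)c2c1O[C@H](c1ccc(OCc3ccccc3)c(OCc3ccccc3)c1)[C@@H](O)C2=O | intermediate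
8 | (2S,3R)-5,7-bis(benzyloxy)-2-[3-(benzyloxy)-4-hydroxyphenyl]-3-[(2R,3R)-7-(benzyloxy)-2-[3,4-bis(benzyloxy)phenyl]-3,5-dihydroxy-4-oxo-3,4-dihydro-2H-chromen-8-yl]-2,3-dihydro-4H-chromen-4-one | O=C1c2c(OCc3ccccc3)cc(OCc3ccccc3)cc2O[C@H](c2ccc(O)c(OCc3ccccc3)c2)[C@H]1c1c(OCc2ccccc2)cc(O)c2c1O[C@H](c1ccc(OCc3ccccc3)c(OCc3ccccc3)c1)[C@@H](O)C2=O | intermediate
9 | (2S,3R)-2-(3,4-dihydroxyphenyl)-3-[(2R,3R)-2-(3,4-dihydroxyphenyl)-3,5,7-trihydroxy-4-oxo-3,4-dihydro-2H-chromen-8-yl]-5,7-dihydroxy-2,3-dihydro-4H-chromen-4-one | O=C1c2c(O)cc(O)cc2O[C@H](c2ccc(O)c(O)c2)[C@H]1c1c(O)cc(O)c2c1O[C@H](c1ccc(O)c(O)c1)[C@@H](O)C2=O | target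

## Step count and risks

Total step count: 5. Longest linear sequence: 4 steps (3 → 4 → 6 → 8 → 9).

The three steps most likely to fail, most risky first:

**Step 4.** The chalcone radical may self-couple to 8–5 or 8–O–4 type dimers instead of cross-coupling. Attack may occur at C6 of 2 or through C5 of the chalcone phenol ring. The product phenol may be over-oxidised. There is no facial control, so at best half of the coupled material is 8. The unwanted trans diastereomer can be re-equilibrated through the open chalcone with NaOAc in EtOH and separated again.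

Fallback, a polar route to the same C3–C8'' bond, setting out from 4 and 2 and coming back at 8. SeO2 (dioxane/H2O, 90 °C) oxidises the acetyl group of 4 to the arylglyoxal 2-[2,4-bis(benzyloxy)-6-hydroxyphenyl]-2-oxoacetaldehyde F1. Friedel–Crafts hydroxyalkylation of 2 at C8 by the aldehyde carbon of F1 (TsOH cat., CH2Cl2/HFIP, rt) gives the α-hydroxy ketone (2R,3R)-7-(benzyloxy)-8-{2-[2,4-bis(benzyloxy)-6-hydroxyphenyl]-1-hydroxy-2-oxoethyl}-2-[3,4-bis(benzyloxy)phenyl]-3,5-dihydroxy-2,3-dihydro-4H-chromen-4-one F2. Ionic hydrogenation (Et3SiH, CF3CO2H, CH2Cl2, −20 °C) removes the doubly activated benzylic hydroxyl and gives the deoxybenzoin (2R,3R)-7-(benzyloxy)-8-{2-[2,4-bis(benzyloxy)-6-hydroxyphenyl]-2-oxoethyl}-2-[3,4-bis(benzyloxy)phenyl]-3,5-dihydroxy-2,3-dihydro-4H-chromen-4-one F3. Knoevenagel-type condensation of F3 with 5 (piperidine, EtOH, reflux) gives the α-aryl chalcone (2R,3R)-7-(benzyloxy)-8-{1-[2,4-bis(benzyloxy)-6-hydroxyphenyl]-3-[3-(benzyloxy)-4-hydroxyphenyl]-1-oxoprop-2-en-2-yl}-2-[3,4-bis(benzyloxy)phenyl]-3,5-dihydroxy-2,3-dihydro-4H-chromen-4-one F4. F4 is not isolated: its 2'-OH closes ring C by 6-endo oxa-Michael addition (the chalcone-to-flavanone cyclisation) to the trans-2,3-diaryl chromanone, and the (2S,3R) diastereomer, separated by HPLC as in the main route, is 8.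

**Step 3.** The free 4-OH of 5 is deprotonated and deactivates the aldehyde, the 2,6-disubstituted acetophenone is hindered, and the chalcone may close to the flavanone.

Fallback, an olefination in place of the aldol, setting out from 4 and coming back at 6. CuBr2 (EtOAc/CHCl3, reflux) gives 2-bromo-1-[2,4-bis(benzyloxy)-6-hydroxyphenyl]ethan-1-one F5. PPh3 (toluene, rt) gives {2-[2,4-bis(benzyloxy)-6-hydroxyphenyl]-2-oxoethyl}triphenylphosphonium bromide F6. Aqueous Na2CO3 gives the stabilised ylide 1-[2,4-bis(benzyloxy)-6-hydroxyphenyl]-2-(triphenyl-λ5-phosphanylidene)ethan-1-one F7. Wittig reaction of F7 with 5 (toluene, 100 °C) gives the E-chalcone 6 without strong base.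

**Step 5.** Six benzyl ethers must be removed without hydrogenolysis of the two benzylic ring C2–O bonds or reduction of the ketones.

Fallback, non-reductive Lewis-acid dealkylation in place of hydrogenolysis, setting out from 8 and coming back at 9: BCl3 with pentamethylbenzene as benzyl-cation scavenger (CH2Cl2, −78 °C), then MeOH quench. It makes no new compound (F0).

## Further compounds

F1 | step 4 | 2-[2,4-bis(benzyloxy)-6-hydroxyphenyl]-2-oxoacetaldehyde | O=CC(=O)c1c(O)cc(OCc2ccccc2)cc1OCc1ccccc1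
F2 | step 4 | (2R,3R)-7-(benzyloxy)-8-{2-[2,4-bis(benzyloxy)-6-hydroxyphenyl]-1-hydroxy-2-oxoethyl}-2-[3,4-bis(benzyloxy)phenyl]-3,5-dihydroxy-2,3-dihydro-4H-chromen-4-one (both carbinol epimers) | O=C(c1c(O)cc(OCc2ccccc2)cc1OCc1ccccc1)C(O)c1c(OCc2ccccc2)cc(O)c2c1O[C@H](c1ccc(OCc3ccccc3)c(OCc3ccccc3)c1)[C@@H](O)C2=O
F3 | step 4 | (2R,3R)-7-(benzyloxy)-8-{2-[2,4-bis(benzyloxy)-6-hydroxyphenyl]-2-oxoethyl}-2-[3,4-bis(benzyloxy)phenyl]-3,5-dihydroxy-2,3-dihydro-4H-chromen-4-one | O=C(c1c(O)cc(OCc2ccccc2)cc1OCc1ccccc1)Cc1c(OCc2ccccc2)cc(O)c2c1O[C@H](c1ccc(OCc3ccccc3)c(OCc3ccccc3)c1)[C@@H](O)C2=O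
F4 | step 4 | (2R,3R)-7-(benzyloxy)-8-{1-[2,4-bis(benzyloxy)-6-hydroxyphenyl]-3-[3-(benzyloxy)-4-hydroxyphenyl]-1-oxoprop-2-en-2-yl}-2-[3,4-bis(benzyloxy)phenyl]-3,5-dihydroxy-2,3-dihydro-4H-chromen-4-one (alkene geometry not fixed) | O=C(c1c(O)cc(OCc2ccccc2)cc1OCc1ccccc1)C(=Cc1ccc(O)c(OCc2ccccc2)c1)c1c(OCc2ccccc2)cc(O)c2c1O[C@H](c1ccc(OCc3ccccc3)c(OCc3ccccc3)c1)[C@@H](O)C2=O
F5 | step 3 | 2-bromo-1-[2,4-bis(benzyloxy)-6-hydroxyphenyl]ethan-1-one | O=C(CBr)c1c(O)cc(OCc2ccccc2)cc1OCc1ccccc1
F6 | step 3 | {2-[2,4-bis(benzyloxy)-6-hydroxyphenyl]-2-oxoethyl}triphenylphosphonium bromide | O=C(C[P+](c1ccccc1)(c1ccccc1)c1ccccc1)c1c(O)cc(OCc2ccccc2)cc1OCc1ccccc1.[Br-]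
F7 | step 3 | 1-[2,4-bis(benzyloxy)-6-hydroxyphenyl]-2-(triphenyl-λ5-phosphanylidene)ethan-1-one | O=C(C=P(c1ccccc1)(c1ccccc1)c1ccccc1)c1c(O)cc(OCc2ccccc2)cc1OCc1ccccc1
F0 | step 5 | none | none
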